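**Plan**

- Retrosynthesis: the chromone is cut at O1–C2 and C2–C3 (chalcone route), giving a dibenzyl-protected phloroacetophenone (ring A) and 2,3,4,5-tetramethoxybenzaldehyde (ring B plus C2).
- Ring B is then cut at C1'–C2' back to a 4-alkynyl-4-hydroxycyclobutenone, and that at C5'–C6' to dimethyl squarate and 3,3-diethoxypropyne.
- Enabling feature: ring B carries oxygen on four contiguous carbons, C2'–C5', with the C3'/C4' methoxy pair flanked by the para-related C2' and C5' oxygens. This is the oxidation pattern of the four squarate carbons; C1' and C6' map onto the two alkyne carbons, and the acetal carbon becomes C2 of ring C.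
- Forward order: acetylide addition, thermal ring expansion to the quinone (ring B), reductive methylation, acetal hydrolysis, aldol condensation with the ring A ketone, oxidative closure of ring C, debenzylation.
- Stereochemistry: the target is achiral. The racemic carbinol centre of the cyclobutenone is destroyed in the ring expansion, and the E-enone of the chalcone is consumed on cyclization.

Key step: step 2

Assumption: commercial 2',4',6'-trihydroxyacetophenone monohydrate is dried to the anhydrous phenol 11 before use.

**Route**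

Step 1
Reactants: 1 dimethyl squarate (3,4-dimethoxycyclobut-3-ene-1,2-dione); 2 3,3-diethoxyprop-1-yne
Product: 4 4-(3,3-diethoxyprop-1-yn-1-yl)-4-hydroxy-2,3-dimethoxycyclobut-2-en-1-one (racemic), via lithium acetylide 3 (not isolated)
Conditions: 2, n-BuLi, THF, –78 °C; cannulate into 1, THF, –78 °C; aq. NH4Cl quench at –78 °C
Reagents that add atoms: none
Why: 1,2-Carbonyl addition of a lithium acetylide to one carbonyl of a squarate diester at low temperature is the standard entry to 4-alkynyl-4-hydroxycyclobutenones and should stop at mono-addition under inverse addition; the new carbinol centre forms as a racemate and is erased in step 2.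

Step 2
Reactants: 4 4-(3,3-diethoxyprop-1-yn-1-yl)-4-hydroxy-2,3-dimethoxycyclobut-2-en-1-one
Product: 7 5-(diethoxymethyl)-2,3-dimethoxycyclohexa-2,5-diene-1,4-dione, via enynyl ketene 5 (not isolated), via aryl phenoxyl diradical 6 (not isolated)
Conditions: p-xylene (degassed, 0.02 M), 138 °C, Ar
Reagents that add atoms: none
Why: Heating should trigger conrotatory four-electron opening of the cyclobutenone C1–C4 bond, the hydroxyl donor rotating outward so that the alkyne lies inward in (Z)-ketene 5. The ketene carbon then bonds to the distal alkyne carbon (future C2'–C1'), a six-membered closure of the enynyl ketene that gives ring B as the aromatic diradical 6, with a phenoxyl oxygen and a sigma radical on future C6'. Transfer of the neighbouring hydroxyl hydrogen to that sigma radical delivers quinone 7; the closest known reaction is the Moore rearrangement of squarate-derived 4-alkynyl-4-hydroxycyclobutenones to 2,3-dialkoxy-1,4-benzoquinones. No stereocentre is formed, and the racemic carbinol centre of 4 disappears. The selectivity needed is six-membered over five-membered closure (the latter would give an alkylidenecyclopentenedione); it is secured because the sp3 acetal substituent cannot stabilize the exocyclic vinyl radical of the five-membered path, unlike aryl, silyl or alkoxy groups.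

Step 3
Reactants: 7 5-(diethoxymethyl)-2,3-dimethoxycyclohexa-2,5-diene-1,4-dione
Product: 9 1-(diethoxymethyl)-2,3,4,5-tetramethoxybenzene, via hydroquinone 8 (not isolated)
Conditions: Na2S2O4, Bu4NBr (cat.), THF/H2O, rt, Ar; then aq. KOH, Me2SO4, 0 °C to rt
Reagents that add atoms: dimethyl sulfate, COS(=O)(=O)OC
Why: Reductive methylation of a quinone: dithionite reduces 7 to the hydroquinone, and phase-transfer Williamson O-alkylation under basic, acetal-safe conditions should cap both phenoxides before they reoxidize.

Step 4
Reactants: 9 1-(diethoxymethyl)-2,3,4,5-tetramethoxybenzene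
Product: 10 2,3,4,5-tetramethoxybenzaldehyde
Conditions: 1 M HCl, THF, rt
Reagents that add atoms: water, O
Why: Acid-catalysed acetal hydrolysis of an electron-rich benzylic acetal is fast at room temperature, and the aryl methyl ethers are inert to dilute aqueous acid.

Step 5
Reactants: 11 2',4',6'-trihydroxyacetophenone
Product: 12 1-[2,4-bis(benzyloxy)-6-hydroxyphenyl]ethan-1-one
Conditions: BnBr (2.1 equiv), K2CO3, acetone, reflux
Reagents that add atoms: benzyl bromide, BrCc1ccccc1
Why: Williamson etherification; the hydroxyl hydrogen-bonded to the acetyl carbonyl is the least nucleophilic, so two equivalents of BnBr should alkylate the 4'-OH and one ortho OH and leave the chelated phenol free.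

Step 6
Reactants: 10 2,3,4,5-tetramethoxybenzaldehyde; 12 1-[2,4-bis(benzyloxy)-6-hydroxyphenyl]ethan-1-one
Product: 13 (E)-1-[2,4-bis(benzyloxy)-6-hydroxyphenyl]-3-(2,3,4,5-tetramethoxyphenyl)prop-2-en-1-one
Conditions: KOH (50% aq.), EtOH/THF, rt
Reagents that add atoms: none
Why: Claisen–Schmidt (crossed aldol) condensation: the non-enolizable aldehyde traps the acetophenone enolate, and E1cB dehydration should give the thermodynamically preferred E-enone.

Step 7
Reactants: 13 (E)-1-[2,4-bis(benzyloxy)-6-hydroxyphenyl]-3-(2,3,4,5-tetramethoxyphenyl)prop-2-en-1-one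
Product: 14 5,7-bis(benzyloxy)-2-(2,3,4,5-tetramethoxyphenyl)-4H-chromen-4-one
Conditions: I2 (10 mol%), DMSO, 120 °C
Reagents that add atoms: none
Why: Iodine-catalysed oxidative cyclization of a 2'-hydroxychalcone: the free phenol closes onto the enone to form O1–C2 and the heterocycle is dehydrogenated, DMSO regenerating iodine from HI; benzyl and methyl aryl ethers tolerate these conditions.

Step 8
Reactants: 14 5,7-bis(benzyloxy)-2-(2,3,4,5-tetramethoxyphenyl)-4H-chromen-4-one
Product: 15 5,7-dihydroxy-2',3',4',5'-tetramethoxyflavone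
Conditions: H2 (1 atm), 10% Pd/C, THF/MeOH, rt
Reagents that add atoms: none
Why: Heterogeneous hydrogenolysis of aryl benzyl ethers at atmospheric pressure should outpace reduction of the chromone C2–C3 double bond, and the four methyl ethers are untouched.

**Compound list**

1 | dimethyl squarate (3,4-dimethoxycyclobut-3-ene-1,2-dione) | COC1=C(OC)C(=O)C1=O | starting material
2 | 3,3-diethoxyprop-1-yne | C#CC(OCC)OCC | starting material
3 | (3,3-diethoxyprop-1-yn-1-yl)lithium (not isolated) | [Li]C#CC(OCC)OCC | intermediate
4 | 4-(3,3-diethoxyprop-1-yn-1-yl)-4-hydroxy-2,3-dimethoxycyclobut-2-en-1-one (racemic) | CCOC(OCC)C#CC1(O)C(OC)=C(OC)C1=O | intermediate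
5 | (3Z)-7,7-diethoxy-4-hydroxy-2,3-dimethoxyhepta-1,3-dien-5-yn-1-one, the enynyl ketene (not isolated) | O=C=C(OC)/C(OC)=C(/O)C#CC(OCC)OCC | intermediate
6 | 6-(diethoxymethyl)-4-hydroxy-2,3-dimethoxyphenoxyl carrying a sigma radical at C5, the aryl phenoxyl diradical (not isolated) | CCOC(OCC)c1[c]c(O)c(OC)c(OC)c1[O] | intermediate
7 | 5-(diethoxymethyl)-2,3-dimethoxycyclohexa-2,5-diene-1,4-dione | CCOC(OCC)C1=CC(=O)C(OC)=C(OC)C1=O | intermediate
8 | 5-(diethoxymethyl)-2,3-dimethoxybenzene-1,4-diol (not isolated) | CCOC(OCC)c1cc(O)c(OC)c(OC)c1O | intermediate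
9 | 1-(diethoxymethyl)-2,3,4,5-tetramethoxybenzene | CCOC(OCC)c1cc(OC)c(OC)c(OC)c1OC | intermediate
10 | 2,3,4,5-tetramethoxybenzaldehyde | COc1cc(C=O)c(OC)c(OC)c1OC | intermediate
11 | 2',4',6'-trihydroxyacetophenone | CC(=O)c1c(O)cc(O)cc1O | starting material
12 | 1-[2,4-bis(benzyloxy)-6-hydroxyphenyl]ethan-1-one | CC(=O)c1c(O)cc(OCc2ccccc2)cc1OCc1ccccc1 | intermediate
13 | (E)-1-[2,4-bis(benzyloxy)-6-hydroxyphenyl]-3-(2,3,4,5-tetramethoxyphenyl)prop-2-en-1-one | COc1cc(/C=C/C(=O)c2c(O)cc(OCc3ccccc3)cc2OCc2ccccc2)c(OC)c(OC)c1OC | intermediate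
14 | 5,7-bis(benzyloxy)-2-(2,3,4,5-tetramethoxyphenyl)-4H-chromen-4-one | COc1cc(-c2cc(=O)c3c(OCc4ccccc4)cc(OCc4ccccc4)cc3o2)c(OC)c(OC)c1OC | intermediate
15 | 5,7-dihydroxy-2',3',4',5'-tetramethoxyflavone | COc1cc(-c2cc(=O)c3c(O)cc(O)cc3o2)c(OC)c(OC)c1OC | target

**Step count**

Total: 8 steps. Longest linear sequence: 7 steps (steps 1–4, then 6–8); step 5 is a one-step side branch.

**Steps most likely to fail**

Step 2. The enynyl ketene may close through its proximal alkyne carbon to a five-membered ring, or may be consumed intermolecularly before it cyclizes. The fallback replaces the diradical closure by a concerted six-electron electrocyclization, for which no five-membered alternative exists.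
- It sets out from 1 and 2.
- Radical hydrostannation of 2 (Bu3SnH, AIBN, 85 °C) should give (E)-tributyl(3,3-diethoxyprop-1-en-1-yl)stannane F1.
- Tin–lithium exchange with n-BuLi in THF at –78 °C gives (E)-(3,3-diethoxyprop-1-en-1-yl)lithium F2.
- Addition of F2 to 1 at –78 °C gives 4-[(E)-3,3-diethoxyprop-1-en-1-yl]-4-hydroxy-2,3-dimethoxycyclobut-2-en-1-one (racemic) F3.
- Heating F3 in toluene opens it to (3Z,5E)-7,7-diethoxy-4-hydroxy-2,3-dimethoxyhepta-1,3,5-trien-1-one F4.
- F4 closes to 6-(diethoxymethyl)-4-hydroxy-2,3-dimethoxycyclohexa-2,4-dien-1-one (racemic) F5, which tautomerizes to hydroquinone 8.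
- The fallback comes back to the route at 8, which is methylated with aq. KOH/Me2SO4 as in the second half of step 3 to give 9.

Step 3. The acetal may hydrolyse early in the mildly acidic dithionite phase, the electron-rich hydroquinone dianion may reoxidize in air, or the hindered phenoxide between the acetal and a methoxy group may alkylate incompletely. The fallback removes the acid-labile group before the sensitive stage.
- It sets out from 7.
- Reduction with Na2S2O4 in EtOAc/water gives 8, which is deliberately hydrolysed with 1 M HCl in THF to 2,5-dihydroxy-3,4-dimethoxybenzaldehyde F6, a chelated and less oxidizable hydroquinone.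
- Exhaustive methylation of F6 with MeI and K2CO3 in DMF gives aldehyde 10, where the fallback comes back to the route; step 4 is then not needed.

Step 7. Cyclization may stop at the saturated heterocycle, iodine may substitute the electron-rich ring A at C6 or C8, or HI may strip the 5-O-benzyl group. The fallback is iodine-free and separates ring closure from dehydrogenation.
- It sets out from 13.
- Oxa-Michael closure with NaOAc in refluxing EtOH gives 5,7-bis(benzyloxy)-2-(2,3,4,5-tetramethoxyphenyl)chroman-4-one (racemic) F7.
- Dehydrogenation of F7 with DDQ in refluxing dioxane gives 14, where the fallback comes back to the route.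

Further compounds
F1 | step 2 | (E)-tributyl(3,3-diethoxyprop-1-en-1-yl)stannane | CCCC[Sn](CCCC)(CCCC)/C=C/C(OCC)OCC
F2 | step 2 | (E)-(3,3-diethoxyprop-1-en-1-yl)lithium | [Li]/C=C/C(OCC)OCC
F3 | step 2 | 4-[(E)-3,3-diethoxyprop-1-en-1-yl]-4-hydroxy-2,3-dimethoxycyclobut-2-en-1-one (racemic) | CCOC(OCC)/C=C/C1(O)C(OC)=C(OC)C1=O
F4 | step 2 | (3Z,5E)-7,7-diethoxy-4-hydroxy-2,3-dimethoxyhepta-1,3,5-trien-1-one | O=C=C(OC)/C(OC)=C(/O)\C=C\C(OCC)OCC
F5 | step 2 | 6-(diethoxymethyl)-4-hydroxy-2,3-dimethoxycyclohexa-2,4-dien-1-one (racemic) | O=C1C(OC)=C(OC)C(O)=CC1C(OCC)OCC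
F6 | step 3 | 2,5-dihydroxy-3,4-dimethoxybenzaldehyde | O=Cc1cc(O)c(OC)c(OC)c1O
F7 | step 7 | 5,7-bis(benzyloxy)-2-(2,3,4,5-tetramethoxyphenyl)chroman-4-one (racemic) | COc1cc(C2CC(=O)c3c(OCc4ccccc4)cc(OCc4ccccc4)cc3O2)c(OC)c(OC)c1OC
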